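The ten-membered carbocycle is opened at C4–C5, the single bond between the two allylic methylenes of its ring-cis,cis 1,5-diene (C2=C3–C4–C5–C6=C7); both carbons then carry the same electrophilic polarity. A nickel(0) reductive allyl–allyl coupling of an open-chain C4,C5-bis(allylic bromide) forms this bond and the ring in one operation without touching a stereocentre. The precursor already holds everything else: the C1/C9/C10 triad (Evans syn aldol, then hydroxyl-directed anti reduction), the Z C2=C3 alkene (from a Z-vinyl iodide), the E C6=C7 enoate (Horner–Wadsworth–Emmons), silyl ethers at C1 and C9 and a fluoride-labile ester.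

Key step: step 16

Remark: locants C1–C10 are those of the target ring (C1 allylic CH–O, C3 C–CH3, C7 C–CO2H, C9 CH–O, C10 CH–iPr) and are kept for open-chain compounds; 2-[(4-methoxybenzyl)oxy]acetaldehyde is taken as a catalogue aldehyde, chosen because its ether can be cleaved oxidatively in the presence of alkenes.

Step 1
Reactants: 1 (S)-4-benzyl-2-oxazolidinone; 2 3-methylbutanoyl chloride
Product: 3 (S)-4-benzyl-3-(3-methylbutanoyl)oxazolidin-2-one
Conditions: n-BuLi, THF, −78 °C; then 2, −78 → 0 °C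
Reagents that add atoms: none
Why: N-acylation of the lithiated oxazolidinone by the acid chloride is a standard imide formation that leaves the auxiliary stereocentre untouched.

Step 2
Reactants: 3 (S)-4-benzyl-3-(3-methylbutanoyl)oxazolidin-2-one; 4 2-[(4-methoxybenzyl)oxy]acetaldehyde
Product: 7 (S)-4-benzyl-3-[(2S,3S)-3-hydroxy-4-[(4-methoxybenzyl)oxy]-2-(propan-2-yl)butanoyl]oxazolidin-2-one, via Z-boron enolate 5 (not isolated), via boron aldolate 6 (not isolated)
Conditions: Bu2BOTf, Et3N, CH2Cl2, 0 °C; then 4, −78 → 0 °C; H2O2, pH 7 buffer–MeOH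
Reagents that add atoms: none
Why: Evans syn aldol: the Z-boron enolate reacts through a closed chair transition state on the face away from the benzyl group, which should set C10 and C9 (syn; 2S,3S in the adduct) in one step.

Step 3
Reactants: 7 (S)-4-benzyl-3-[(2S,3S)-3-hydroxy-4-[(4-methoxybenzyl)oxy]-2-(propan-2-yl)butanoyl]oxazolidin-2-one
Product: 8 (2S,3S)-3-hydroxy-N-methoxy-4-[(4-methoxybenzyl)oxy]-N-methyl-2-(propan-2-yl)butanamide
Conditions: MeNHOMe·HCl (3 equiv), AlMe3 (3 equiv), CH2Cl2, −20 → 0 °C; Rochelle salt work-up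
Reagents that add atoms: N,O-dimethylhydroxylamine hydrochloride, CNOC.Cl
Why: Weinreb transamidation: the aluminium amide, anchored by the free C9 hydroxyl, should cleave the exocyclic imide carbonyl selectively and release the auxiliary without epimerising C10.

Step 4
Reactants: 9 propargyl alcohol
Product: 11 (Z)-3-iodo-2-methylprop-2-en-1-ol, via vinylmagnesium alkoxide 10 (not isolated)
Conditions: MeMgBr (2.5 equiv), CuI (10 mol%), THF, −10 → 23 °C; then I2, −78 → 0 °C
Reagents that add atoms: methylmagnesium bromide, C[Mg]Br; iodine, II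
Why: Copper-catalysed anti-carbomagnesiation of the propargylic magnesium alkoxide places methyl on the internal carbon and magnesium on the terminal carbon cis to CH2O (five-membered chelate), so iodinolysis with retention should give the Z iodide.

Step 5
Reactants: 11 (Z)-3-iodo-2-methylprop-2-en-1-ol
Product: 12 (Z)-tert-butyl[(3-iodo-2-methylprop-2-en-1-yl)oxy]dimethylsilane
Conditions: TBSCl, imidazole, DMF, 0 → 23 °C
Reagents that add atoms: tert-butyldimethylsilyl chloride, CC(C)(C)[Si](C)(C)Cl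
Why: Standard silylation of a primary alcohol masks the future C4 oxygen for the lithiation.

Step 6
Reactants: 12 (Z)-tert-butyl[(3-iodo-2-methylprop-2-en-1-yl)oxy]dimethylsilane; 8 (2S,3S)-3-hydroxy-N-methoxy-4-[(4-methoxybenzyl)oxy]-N-methyl-2-(propan-2-yl)butanamide
Product: 14 (2Z,5S,6S)-1-[(tert-butyldimethylsilyl)oxy]-6-hydroxy-7-[(4-methoxybenzyl)oxy]-2-methyl-5-(propan-2-yl)hept-2-en-4-one, via Z-vinyllithium 13 (not isolated)
Conditions: 12 (2.5 equiv), t-BuLi (5 equiv), Et2O, −78 °C; then 8, THF, −78 → −40 °C; AcOH quench at −78 °C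
Reagents that add atoms: none
Why: Weinreb ketone synthesis: iodine–lithium exchange and acylation both retain alkene geometry, one equivalent of 13 deprotonates C9–OH and the chelated tetrahedral intermediate prevents over-addition, so the Z-enone (C1 ketone) should result.

Step 7
Reactants: 14 (2Z,5S,6S)-1-[(tert-butyldimethylsilyl)oxy]-6-hydroxy-7-[(4-methoxybenzyl)oxy]-2-methyl-5-(propan-2-yl)hept-2-en-4-one
Product: 15 (2Z,4R,5R,6S)-1-[(tert-butyldimethylsilyl)oxy]-7-[(4-methoxybenzyl)oxy]-2-methyl-5-(propan-2-yl)hept-2-ene-4,6-diol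
Conditions: Me4NBH(OAc)3, MeCN–AcOH (1:1), −30 °C
Reagents that add atoms: none
Why: Evans–Saksena reduction: the C9 hydroxyl binds boron and delivers hydride intramolecularly through a chair transition state, which should set C1 anti to C9 (1,3-anti diol) by 1,2-reduction only.

Step 8
Reactants: 15 (2Z,4R,5R,6S)-1-[(tert-butyldimethylsilyl)oxy]-7-[(4-methoxybenzyl)oxy]-2-methyl-5-(propan-2-yl)hept-2-ene-4,6-diol
Product: 16 (2Z,4R,5R,6S)-1,4,6-tris[(tert-butyldimethylsilyl)oxy]-7-[(4-methoxybenzyl)oxy]-2-methyl-5-(propan-2-yl)hept-2-ene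
Conditions: TBSOTf (3 equiv), 2,6-lutidine, CH2Cl2, −78 → 0 °C
Reagents that add atoms: tert-butyldimethylsilyl trifluoromethanesulfonate, CC(C)(C)[Si](C)(C)OS(=O)(=O)C(F)(F)F
Why: Silyl triflate silylation caps both hindered secondary hydroxyls; two acyclic silyl ethers are preferred to a cyclic acetal, which would tie the anti-1,3-diol into a ring and hinder folding for the macrocyclisation.

Step 9
Reactants: 16 (2Z,4R,5R,6S)-1,4,6-tris[(tert-butyldimethylsilyl)oxy]-7-[(4-methoxybenzyl)oxy]-2-methyl-5-(propan-2-yl)hept-2-ene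
Product: 17 (2S,3R,4R,5Z)-2,4,7-tris[(tert-butyldimethylsilyl)oxy]-6-methyl-3-(propan-2-yl)hept-5-en-1-ol
Conditions: DDQ, CH2Cl2–pH 7 buffer (10:1), 0 °C
Reagents that add atoms: none
Why: Oxidative cleavage of the p-methoxybenzyl ether by DDQ should free the C8 hydroxyl while sparing the silyl ethers and the trisubstituted alkene.

Step 10
Reactants: 17 (2S,3R,4R,5Z)-2,4,7-tris[(tert-butyldimethylsilyl)oxy]-6-methyl-3-(propan-2-yl)hept-5-en-1-ol
Product: 18 (2Z,4R,5R,6S)-1,4,6-tris[(tert-butyldimethylsilyl)oxy]-7-iodo-2-methyl-5-(propan-2-yl)hept-2-ene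
Conditions: I2, PPh3, imidazole, CH2Cl2, 0 → 23 °C
Reagents that add atoms: iodine, II
Why: Appel-type iodination converts the primary C8 alcohol into the iodide under neutral conditions; the iodide is preferred to a sulfonate ester, which the C1 silyl ether oxygen could displace to form a tetrahydrofuran.

Step 11
Reactants: 19 diethylphosphonoacetic acid; 20 2-(trimethylsilyl)ethanol
Product: 21 2-(trimethylsilyl)ethyl 2-(diethoxyphosphoryl)acetate
Conditions: DCC, DMAP (cat.), CH2Cl2, 0 → 23 °C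
Reagents that add atoms: none
Why: Steglich esterification provides the phosphonoacetate that carries the fluoride-labile ester needed at the end.

Step 12
Reactants: 18 (2Z,4R,5R,6S)-1,4,6-tris[(tert-butyldimethylsilyl)oxy]-7-iodo-2-methyl-5-(propan-2-yl)hept-2-ene; 21 2-(trimethylsilyl)ethyl 2-(diethoxyphosphoryl)acetate
Product: 22 2-(trimethylsilyl)ethyl (4R,5S,6R,7Z)-4,6,9-tris[(tert-butyldimethylsilyl)oxy]-2-(diethoxyphosphoryl)-8-methyl-5-(propan-2-yl)non-7-enoate (C2 epimers)
Conditions: 21 (3 equiv), NaH, DMF, 0 °C; then 18, 60 °C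
Reagents that add atoms: none
Why: SN2 C-alkylation of the phosphonate-stabilised carbanion by the primary iodide forms C7–C8; excess nucleophile limits dialkylation, and the new C7 centre is destroyed in the next step.

Step 13
Reactants: 22 2-(trimethylsilyl)ethyl (4R,5S,6R,7Z)-4,6,9-tris[(tert-butyldimethylsilyl)oxy]-2-(diethoxyphosphoryl)-8-methyl-5-(propan-2-yl)non-7-enoate; 23 (tert-butyldimethylsilyloxy)acetaldehyde
Product: 24 2-(trimethylsilyl)ethyl (2E,4R,5S,6R,7Z)-4,6,9-tris[(tert-butyldimethylsilyl)oxy]-2-{2-[(tert-butyldimethylsilyl)oxy]ethylidene}-8-methyl-5-(propan-2-yl)non-7-enoate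
Conditions: NaH, THF, 0 °C; then 23, 0 → 23 °C
Reagents that add atoms: none
Why: Horner–Wadsworth–Emmons olefination of the stabilised α-substituted phosphonate is under thermodynamic control and should place the ester trans to C5 (E, with C5 cis to C8 as the ring requires); any Z isomer is separable by chromatography.

Step 14
Reactants: 24 2-(trimethylsilyl)ethyl (2E,4R,5S,6R,7Z)-4,6,9-tris[(tert-butyldimethylsilyl)oxy]-2-{2-[(tert-butyldimethylsilyl)oxy]ethylidene}-8-methyl-5-(propan-2-yl)non-7-enoate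
Product: 25 2-(trimethylsilyl)ethyl (2E,4R,5S,6R,7Z)-4,6-bis[(tert-butyldimethylsilyl)oxy]-9-hydroxy-2-(2-hydroxyethylidene)-8-methyl-5-(propan-2-yl)non-7-enoate
Conditions: HF·pyridine, pyridine, THF, 0 °C
Reagents that add atoms: none
Why: Pyridine-buffered fluoride desilylation is selective for the two primary allylic silyl ethers over the two hindered secondary ones and should leave the silylethyl ester intact; the E geometry keeps C5–OH away from the ester.

Step 15
Reactants: 25 2-(trimethylsilyl)ethyl (2E,4R,5S,6R,7Z)-4,6-bis[(tert-butyldimethylsilyl)oxy]-9-hydroxy-2-(2-hydroxyethylidene)-8-methyl-5-(propan-2-yl)non-7-enoate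
Product: 26 2-(trimethylsilyl)ethyl (2E,4R,5S,6R,7Z)-9-bromo-2-(2-bromoethylidene)-4,6-bis[(tert-butyldimethylsilyl)oxy]-8-methyl-5-(propan-2-yl)non-7-enoate
Conditions: CBr4, PPh3, CH2Cl2, −20 → 0 °C
Reagents that add atoms: carbon tetrabromide, BrC(Br)(Br)Br
Why: Appel bromination converts both primary allylic alcohols into bromides by SN2 at the CH2 carbons, without allylic shift or loss of alkene geometry.

Step 16
Reactants: 26 2-(trimethylsilyl)ethyl (2E,4R,5S,6R,7Z)-9-bromo-2-(2-bromoethylidene)-4,6-bis[(tert-butyldimethylsilyl)oxy]-8-methyl-5-(propan-2-yl)non-7-enoate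
Product: 27 2-(trimethylsilyl)ethyl (1E,5Z,7R,8S,9R)-7,9-bis[(tert-butyldimethylsilyl)oxy]-5-methyl-8-(propan-2-yl)cyclodeca-1,5-diene-1-carboxylate
Conditions: Ni(CO)4 (5 equiv), NMP, 50 °C, Ar; 26 added by syringe pump over 12 h (final ≤ 2 mM)
Reagents that add atoms: none
Why: Each C–Br bond adds oxidatively to nickel(0) to give η3-allylnickel bromides, which in the polar solvent combine to a bis(allyl)nickel species that reductively eliminates the 1,5-diene and leaves NiBr2. The closest known reaction type is the nickel carbonyl-mediated cyclisation of α,ω-bis(allylic bromides) to macrocyclic 1,5-dienes. The ten-membered ring closes by C4–C5 reductive elimination from the nickel-bridged bis(allyl) intermediate, a tail-to-tail allyl–allyl union run under high dilution. No stereocentre is formed, and C1, C9 and C10 are not involved. The step needs C4–C5 coupling rather than bonding through C2 or C7 (six- or eight-membered vinyl-substituted rings), which the fully substituted, ester-bearing C7 and the C2 terminus flanked by the C1 silyloxy group should enforce, and it needs both ring-cis alkenes, which are preset in 26 and are the least strained outcome if the allyl units equilibrate. Silyl ethers at allylic C1 and at C9 leave the two bromides as the only sites for nickel insertion and suppress β-alkoxide loss.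

Step 17
Reactants: 27 2-(trimethylsilyl)ethyl (1E,5Z,7R,8S,9R)-7,9-bis[(tert-butyldimethylsilyl)oxy]-5-methyl-8-(propan-2-yl)cyclodeca-1,5-diene-1-carboxylate
Product: 28 2-(trimethylsilyl)ethyl (1E,5Z,7R,8S,9R)-7,9-dihydroxy-5-methyl-8-(propan-2-yl)cyclodeca-1,5-diene-1-carboxylate
Conditions: HF·pyridine (excess), pyridine, THF, 0 → 23 °C
Reagents that add atoms: none
Why: Pyridine-buffered fluoride desilylation removes both secondary silyl ethers but not the silylethyl ester, and the weakly acidic, alkoxide-free medium should keep the freed C9 hydroxyl from lactonising onto the C7 ester before it is acetylated.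

Step 18
Reactants: 28 2-(trimethylsilyl)ethyl (1E,5Z,7R,8S,9R)-7,9-dihydroxy-5-methyl-8-(propan-2-yl)cyclodeca-1,5-diene-1-carboxylate
Product: 29 2-(trimethylsilyl)ethyl (1E,5Z,7R,8S,9R)-7,9-diacetoxy-5-methyl-8-(propan-2-yl)cyclodeca-1,5-diene-1-carboxylate
Conditions: Ac2O, DMAP, pyridine, CH2Cl2, 0 → 23 °C
Reagents that add atoms: acetic anhydride, CC(=O)OC(C)=O
Why: DMAP-catalysed acyl transfer acetylates both secondary hydroxyls with retention; once C9–OH is capped, lactonisation onto the ester is no longer possible.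

Step 19
Reactants: 29 2-(trimethylsilyl)ethyl (1E,5Z,7R,8S,9R)-7,9-diacetoxy-5-methyl-8-(propan-2-yl)cyclodeca-1,5-diene-1-carboxylate
Product: 30 (1E,5Z,7R,8S,9R)-7,9-diacetoxy-5-methyl-8-(propan-2-yl)cyclodeca-1,5-diene-1-carboxylic acid
Conditions: TASF, DMF, 0 → 23 °C; then 0.1 M aq. HCl
Reagents that add atoms: none
Why: Fluoride attack at silicon triggers β-elimination of the 2-(trimethylsilyl)ethyl ester (ethene and fluorotrimethylsilane leave) under anhydrous, non-hydrolytic conditions that should spare both acetates and the diene; acidification gives the acid.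

Compound list
1 | (S)-4-benzyl-2-oxazolidinone | O=C1N[C@@H](Cc2ccccc2)CO1 | starting material
2 | 3-methylbutanoyl chloride | CC(C)CC(=O)Cl | starting material
3 | (S)-4-benzyl-3-(3-methylbutanoyl)oxazolidin-2-one | CC(C)CC(=O)N1C(=O)OC[C@@H]1Cc1ccccc1 | intermediate
4 | 2-[(4-methoxybenzyl)oxy]acetaldehyde | COc1ccc(COCC=O)cc1 | starting material
5 | Z-boron enolate: (S)-4-benzyl-3-[(Z)-1-(dibutylboryloxy)-3-methylbut-1-en-1-yl]oxazolidin-2-one | CCCCB(CCCC)O/C(=C\C(C)C)N1C(=O)OC[C@@H]1Cc1ccccc1 | intermediate (not isolated)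
6 | boron aldolate: O-dibutylboryl derivative of 7 | O=C(N1C(=O)OC[C@@H]1Cc1ccccc1)[C@@H](C(C)C)[C@H](OB(CCCC)CCCC)COCc1ccc(OC)cc1 | intermediate (not isolated)
7 | (S)-4-benzyl-3-[(2S,3S)-3-hydroxy-4-[(4-methoxybenzyl)oxy]-2-(propan-2-yl)butanoyl]oxazolidin-2-one | O=C(N1C(=O)OC[C@@H]1Cc1ccccc1)[C@@H](C(C)C)[C@H](O)COCc1ccc(OC)cc1 | intermediate
8 | (2S,3S)-3-hydroxy-N-methoxy-4-[(4-methoxybenzyl)oxy]-N-methyl-2-(propan-2-yl)butanamide | CON(C)C(=O)[C@@H](C(C)C)[C@H](O)COCc1ccc(OC)cc1 | intermediate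
9 | propargyl alcohol (prop-2-yn-1-ol) | C#CCO | starting material
10 | vinylmagnesium alkoxide: bromomagnesium (Z)-3-(bromomagnesio)-2-methylprop-2-en-1-olate | C/C(CO[Mg]Br)=C/[Mg]Br | intermediate (not isolated)
11 | (Z)-3-iodo-2-methylprop-2-en-1-ol | C/C(CO)=C/I | intermediate
12 | (Z)-tert-butyl[(3-iodo-2-methylprop-2-en-1-yl)oxy]dimethylsilane | C/C(CO[Si](C)(C)C(C)(C)C)=C/I | intermediate
13 | Z-vinyllithium: (Z)-{3-[(tert-butyldimethylsilyl)oxy]-2-methylprop-1-en-1-yl}lithium | C/C(CO[Si](C)(C)C(C)(C)C)=C/[Li] | intermediate (not isolated)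
14 | (2Z,5S,6S)-1-[(tert-butyldimethylsilyl)oxy]-6-hydroxy-7-[(4-methoxybenzyl)oxy]-2-methyl-5-(propan-2-yl)hept-2-en-4-one | CC(C)(C)[Si](C)(C)OC/C(C)=C\C(=O)[C@@H](C(C)C)[C@H](O)COCc1ccc(OC)cc1 | intermediate
15 | (2Z,4R,5R,6S)-1-[(tert-butyldimethylsilyl)oxy]-7-[(4-methoxybenzyl)oxy]-2-methyl-5-(propan-2-yl)hept-2-ene-4,6-diol | CC(C)(C)[Si](C)(C)OC/C(C)=C\[C@@H](O)[C@@H](C(C)C)[C@H](O)COCc1ccc(OC)cc1 | intermediate
16 | (2Z,4R,5R,6S)-1,4,6-tris[(tert-butyldimethylsilyl)oxy]-7-[(4-methoxybenzyl)oxy]-2-methyl-5-(propan-2-yl)hept-2-ene | CC(C)(C)[Si](C)(C)OC/C(C)=C\[C@@H](O[Si](C)(C)C(C)(C)C)[C@@H](C(C)C)[C@H](O[Si](C)(C)C(C)(C)C)COCc1ccc(OC)cc1 | intermediate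
17 | (2S,3R,4R,5Z)-2,4,7-tris[(tert-butyldimethylsilyl)oxy]-6-methyl-3-(propan-2-yl)hept-5-en-1-ol | CC(C)(C)[Si](C)(C)OC/C(C)=C\[C@@H](O[Si](C)(C)C(C)(C)C)[C@@H](C(C)C)[C@H](O[Si](C)(C)C(C)(C)C)CO | intermediate
18 | (2Z,4R,5R,6S)-1,4,6-tris[(tert-butyldimethylsilyl)oxy]-7-iodo-2-methyl-5-(propan-2-yl)hept-2-ene | CC(C)(C)[Si](C)(C)OC/C(C)=C\[C@@H](O[Si](C)(C)C(C)(C)C)[C@@H](C(C)C)[C@H](O[Si](C)(C)C(C)(C)C)CI | intermediate
19 | diethylphosphonoacetic acid | CCOP(=O)(CC(=O)O)OCC | starting material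
20 | 2-(trimethylsilyl)ethanol | C[Si](C)(C)CCO | starting material
21 | 2-(trimethylsilyl)ethyl 2-(diethoxyphosphoryl)acetate | CCOP(=O)(CC(=O)OCC[Si](C)(C)C)OCC | intermediate
22 | 2-(trimethylsilyl)ethyl (4R,5S,6R,7Z)-4,6,9-tris[(tert-butyldimethylsilyl)oxy]-2-(diethoxyphosphoryl)-8-methyl-5-(propan-2-yl)non-7-enoate (C2 epimers) | CC(C)(C)[Si](C)(C)OC/C(C)=C\[C@@H](O[Si](C)(C)C(C)(C)C)[C@@H](C(C)C)[C@H](O[Si](C)(C)C(C)(C)C)CC(C(=O)OCC[Si](C)(C)C)P(=O)(OCC)OCC | intermediate
23 | (tert-butyldimethylsilyloxy)acetaldehyde | CC(C)(C)[Si](C)(C)OCC=O | starting material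
24 | 2-(trimethylsilyl)ethyl (2E,4R,5S,6R,7Z)-4,6,9-tris[(tert-butyldimethylsilyl)oxy]-2-{2-[(tert-butyldimethylsilyl)oxy]ethylidene}-8-methyl-5-(propan-2-yl)non-7-enoate | CC(C)(C)[Si](C)(C)OC/C(C)=C\[C@@H](O[Si](C)(C)C(C)(C)C)[C@@H](C(C)C)[C@H](O[Si](C)(C)C(C)(C)C)C/C(C(=O)OCC[Si](C)(C)C)=C\CO[Si](C)(C)C(C)(C)C | intermediate
25 | 2-(trimethylsilyl)ethyl (2E,4R,5S,6R,7Z)-4,6-bis[(tert-butyldimethylsilyl)oxy]-9-hydroxy-2-(2-hydroxyethylidene)-8-methyl-5-(propan-2-yl)non-7-enoate | OC/C(C)=C\[C@@H](O[Si](C)(C)C(C)(C)C)[C@@H](C(C)C)[C@H](O[Si](C)(C)C(C)(C)C)C/C(C(=O)OCC[Si](C)(C)C)=C\CO | intermediate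
26 | 2-(trimethylsilyl)ethyl (2E,4R,5S,6R,7Z)-9-bromo-2-(2-bromoethylidene)-4,6-bis[(tert-butyldimethylsilyl)oxy]-8-methyl-5-(propan-2-yl)non-7-enoate (key-step precursor: C4,C5-dibromide; C1,C9-bis-O-TBS) | CC(C)(C)[Si](C)(C)O[C@H](/C=C(/C)CBr)[C@@H](C(C)C)[C@H](O[Si](C)(C)C(C)(C)C)C/C(C(=O)OCC[Si](C)(C)C)=C\CBr | intermediate
27 | 2-(trimethylsilyl)ethyl (1E,5Z,7R,8S,9R)-7,9-bis[(tert-butyldimethylsilyl)oxy]-5-methyl-8-(propan-2-yl)cyclodeca-1,5-diene-1-carboxylate (key-step product) | CC(C)(C)[Si](C)(C)O[C@@H]1/C=C(/C)CC/C=C(/C(=O)OCC[Si](C)(C)C)C[C@@H](O[Si](C)(C)C(C)(C)C)[C@@H]1C(C)C | intermediate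
28 | 2-(trimethylsilyl)ethyl (1E,5Z,7R,8S,9R)-7,9-dihydroxy-5-methyl-8-(propan-2-yl)cyclodeca-1,5-diene-1-carboxylate | O[C@@H]1/C=C(/C)CC/C=C(/C(=O)OCC[Si](C)(C)C)C[C@@H](O)[C@@H]1C(C)C | intermediate
29 | 2-(trimethylsilyl)ethyl (1E,5Z,7R,8S,9R)-7,9-diacetoxy-5-methyl-8-(propan-2-yl)cyclodeca-1,5-diene-1-carboxylate | CC(=O)O[C@@H]1/C=C(/C)CC/C=C(/C(=O)OCC[Si](C)(C)C)C[C@@H](OC(C)=O)[C@@H]1C(C)C | intermediate
30 | (1E,5Z,7R,8S,9R)-7,9-diacetoxy-5-methyl-8-(propan-2-yl)cyclodeca-1,5-diene-1-carboxylic acid | CC(=O)O[C@@H]1/C=C(/C)CC/C=C(/C(=O)O)C[C@@H](OC(C)=O)[C@@H]1C(C)C | target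

Total step count: 19. Longest linear sequence: 16 steps (steps 1–3, 6–10, 12–19); side branches are steps 4–5 and step 11.

Steps most likely to fail

Step 16 (nickel macrocyclisation). Oligomerisation may outrun ring closure, the allyl units may join through C2 or C7 instead of C4 and C5, and π-allyl isomerisation may erode the cis geometry of either alkene. The fallback forms the same C4–C5 bond by polar, stepwise chemistry; it sets out from 26 and returns at 27. The more electrophilic C5 bromide (γ to the ester) is displaced by sodium benzenesulfinate (1 equiv, DMF, 0 °C) to give the C5 phenyl sulfone–C4 bromide F1. Cs2CO3 in DMF under high dilution then closes the ring by intramolecular alkylation of the sulfone-stabilised C5 carbanion with the C4 allylic bromide, giving the C5-sulfonyl cyclodecadiene F2 (C5 epimers). Palladium-catalysed reductive desulfonylation (Pd(PPh3)4, NaBH4, THF–i-PrOH), with hydride entering at C5, distal to the ester, would give 27.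

Step 12 (phosphonoacetate alkylation). Substitution at the β-branched, β-silyloxy C8 may be slow, so that elimination to the enol ether and dialkylation compete. The fallback replaces alkylation–olefination by ester-enolate alkylation and aldol condensation; it sets out from 18 and returns at 24. The lithium enolate of 2-(trimethylsilyl)ethyl acetate (LDA, THF–DMPU, −78 → −30 °C), a smaller and stronger nucleophile, is alkylated by 18 to give the saturated silylethyl ester F3. Its lithium enolate (LDA, THF, −78 °C) adds to aldehyde 23 to give the β-hydroxy ester F4 (diastereomers). Mesylation (MsCl, Et3N, CH2Cl2, 0 °C) gives the mesylate F5, and DBU-induced E1cB elimination should give the E-enoate 24.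

Step 6 (vinyllithium addition to the free hydroxy amide). The lithium alkoxide of 8 may undergo retro-aldol cleavage, the hindered amide may be attacked at N–OMe instead of at the carbonyl, and the Z-enone may isomerise during work-up. The fallback is a temporary O-silylation that removes the alkoxide; it sets out from 8 and returns at 14. TMSCl and imidazole (CH2Cl2, 0 °C) give the O-trimethylsilyl amide F6. Addition of 13 (1.3 equiv, −78 °C) gives the O-trimethylsilyl Z-enone F7, and citric acid in MeOH at 0 °C removes the trimethylsilyl group to give 14.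

Further compounds
F1 | step 16 | 2-(trimethylsilyl)ethyl (2E,4R,5S,6R,7Z)-9-bromo-4,6-bis[(tert-butyldimethylsilyl)oxy]-8-methyl-2-[2-(phenylsulfonyl)ethylidene]-5-(propan-2-yl)non-7-enoate | CC(C)(C)[Si](C)(C)O[C@H](/C=C(/C)CBr)[C@@H](C(C)C)[C@H](O[Si](C)(C)C(C)(C)C)C/C(C(=O)OCC[Si](C)(C)C)=C\CS(=O)(=O)c1ccccc1
F2 | step 16 | 2-(trimethylsilyl)ethyl (1E,5Z,7R,8S,9R)-7,9-bis[(tert-butyldimethylsilyl)oxy]-5-methyl-3-(phenylsulfonyl)-8-(propan-2-yl)cyclodeca-1,5-diene-1-carboxylate (C3 epimers; ring C5 of the target) | CC(C)(C)[Si](C)(C)O[C@@H]1/C=C(/C)CC(S(=O)(=O)c2ccccc2)/C=C(/C(=O)OCC[Si](C)(C)C)C[C@@H](O[Si](C)(C)C(C)(C)C)[C@@H]1C(C)C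
F3 | step 12 | 2-(trimethylsilyl)ethyl (4R,5S,6R,7Z)-4,6,9-tris[(tert-butyldimethylsilyl)oxy]-8-methyl-5-(propan-2-yl)non-7-enoate | CC(C)(C)[Si](C)(C)OC/C(C)=C\[C@@H](O[Si](C)(C)C(C)(C)C)[C@@H](C(C)C)[C@H](O[Si](C)(C)C(C)(C)C)CCC(=O)OCC[Si](C)(C)C
F4 | step 12 | 2-(trimethylsilyl)ethyl (4R,5S,6R,7Z)-4,6,9-tris[(tert-butyldimethylsilyl)oxy]-2-{2-[(tert-butyldimethylsilyl)oxy]-1-hydroxyethyl}-8-methyl-5-(propan-2-yl)non-7-enoate (diastereomers) | CC(C)(C)[Si](C)(C)OC/C(C)=C\[C@@H](O[Si](C)(C)C(C)(C)C)[C@@H](C(C)C)[C@H](O[Si](C)(C)C(C)(C)C)CC(C(=O)OCC[Si](C)(C)C)C(O)CO[Si](C)(C)C(C)(C)C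
F5 | step 12 | methanesulfonate of F4 | CC(C)(C)[Si](C)(C)OC/C(C)=C\[C@@H](O[Si](C)(C)C(C)(C)C)[C@@H](C(C)C)[C@H](O[Si](C)(C)C(C)(C)C)CC(C(=O)OCC[Si](C)(C)C)C(OS(C)(=O)=O)CO[Si](C)(C)C(C)(C)C
F6 | step 6 | (2S,3S)-N-methoxy-4-[(4-methoxybenzyl)oxy]-N-methyl-2-(propan-2-yl)-3-[(trimethylsilyl)oxy]butanamide | CON(C)C(=O)[C@@H](C(C)C)[C@H](O[Si](C)(C)C)COCc1ccc(OC)cc1
F7 | step 6 | (2Z,5S,6S)-1-[(tert-butyldimethylsilyl)oxy]-7-[(4-methoxybenzyl)oxy]-2-methyl-5-(propan-2-yl)-6-[(trimethylsilyl)oxy]hept-2-en-4-one | CC(C)(C)[Si](C)(C)OC/C(C)=C\C(=O)[C@@H](C(C)C)[C@H](O[Si](C)(C)C)COCc1ccc(OC)cc1
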